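**Retrosynthetic overview**
1. Paraensidimerin C (C30H30N2O4) is two C15H15NO2 monomers. Cut the two ether bonds (O–CMe2 of the trans-fused pyran, O–C(Me) of the bridged pyran) and the two cyclohexane bonds C-b–C-d and C-a–C-c.
2. Both halves come from one monomer, a 2-isopropenyl-2,3-dihydrofuro[3,2-c]quinolinone, whose ring oxygen sits one carbon away from where it ends. The key step is an ionic, acid-catalysed ring expansion (1,2-shift of the aryloxy oxygen, dihydrofuran to dihydropyran, once in each half) coupled to the dimerisation.
3. The dihydrofuran comes from 4-hydroxy-1-methylquinolin-2-one and a C5 allylic dibromide (C-alkylation, then O-closure); the quinolinone comes from N-methylaniline and malonic acid.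
4. Ring order: quinolinone, dihydrofuran, then in the key step 2H-pyran (ring expansion), cyclohexane, trans-fused pyran, bridged pyran.

Labels: in the dimeric compounds the six carbons of the final cyclohexane are C-a (bears CMe2–O), C-b (bears the first quinolinone), C-d (CH2), C-q (C–Me, finally C–O), C-f (CH, finally CH2) and C-c (bears the second quinolinone).
The chiral acid has to give the S configuration at C-b; its sense of induction is to be established on the first run.

**Step 1**
Reactants: 1 N-methylaniline; 2 malonic acid
Product: 4 4-hydroxy-1-methylquinolin-2(1H)-one, via malonamic acid 3 (not isolated)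
Conditions: POCl3 (3 equiv), 90 °C, 2 h; then ice–water
Reagents that add atoms: none
Why: POCl3 activates malonic acid for N-acylation to the malonamic acid, whose second activated carboxyl closes onto the ortho position by intramolecular Friedel–Crafts acylation (Ziegler-type 4-hydroxy-2-quinolinone synthesis), and no stereocentre is formed.

**Step 2**
Reactants: 4 4-hydroxy-1-methylquinolin-2(1H)-one; 5 (E)-1,4-dibromo-2-methylbut-2-ene
Product: 7 racemic 5-methyl-2-(prop-1-en-2-yl)-2,3-dihydrofuro[3,2-c]quinolin-4(5H)-one, via allylic bromide 6 (not isolated)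
Conditions: K2CO3 (2.2 equiv), DMSO, 25 °C
Reagents that add atoms: none
Why: Tandem allylic alkylation of a cyclic 1,3-dicarbonyl, in which C-3 displaces the more reactive prenyl-type bromide (SN2) and the 4-oxygen then closes 5-exo by SN2′ on the remaining allylic bromide to leave the isopropenyl group, the E-alkene of the intermediate being unable to reach the 7-membered SN2 closure; the one stereocentre is formed racemic and is erased in step 3.

**Step 3**
Reactants: 7 racemic 5-methyl-2-(prop-1-en-2-yl)-2,3-dihydrofuro[3,2-c]quinolin-4(5H)-one (two molecules)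
Product: 12 paraensidimerin C, via dienol 8 (not isolated), via N-methylflindersine 9 (not isolated), via seco-dimer 10 (not isolated), via ene-phenol 11 (not isolated)
Conditions: 3,3′-bis(2,4,6-triisopropylphenyl)-1,1′-binaphthyl-2,2′-diyl N-triflylphosphoramide (10 mol %, its enantiomer chosen for S at C-b), toluene/CH2Cl2 1:1, 0.05 M, −30 °C, 48 h; then 40 °C, 12 h
Reagents that add atoms: none
Why: Proposed new method: an enantioselective, stepwise ionic ring-expanding dimerisation in which the chiral acid protonates the lactam carbonyl of 7 and ionises the allylic C–O bond, loss of the benzylic proton gives dienol 8, and reprotonation of 8 at its terminal CH2 gives a hydroxy-stabilised prenyl cation that rests as 2H-pyran 9 (net 1,2-shift of oxygen, dihydrofuran to dihydropyran); within the ion pair with the chiral anion a second molecule of 8 attacks the quinolinone-bearing carbon of this cation through its terminal CH2 (sets C-b, S), the adduct rests as 2H-pyran 10, re-ionises and closes by a chair-like Prins-type cation–olefin cyclisation with all three substituents equatorial (sets C-a and C-c, trans,trans), the tertiary cation is trapped by the neighbouring 4-OH to give the trans-fused pyran of 11, and Markovnikov hydroalkoxylation of the ring alkene by the second 4-OH closes the bridged pyran, whose C-q can only form cis to its quinolinone (the cyclohexane goes to a boat); the closest known reactions are chiral-acid-catalysed additions to in situ vinyl ortho-quinone methides, cationic [4+2] reactions of allyl cations with dienes, and the furo-to-pyrano rearrangements of prenylated quinolinones.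

**Compound list**
1 | N-methylaniline | CNc1ccccc1 | starting material
2 | malonic acid | OC(=O)CC(=O)O | starting material
3 | 3-[methyl(phenyl)amino]-3-oxopropanoic acid (malonamic acid) | CN(C(=O)CC(=O)O)c1ccccc1 | intermediate
4 | 4-hydroxy-1-methylquinolin-2(1H)-one | Cn1c(=O)cc(O)c2ccccc21 | intermediate
5 | (E)-1,4-dibromo-2-methylbut-2-ene | BrC/C(C)=C/CBr | starting material
6 | 3-[(2E)-4-bromo-3-methylbut-2-en-1-yl]-4-hydroxy-1-methylquinolin-2(1H)-one | Cn1c(=O)c(C/C=C(C)/CBr)c(O)c2ccccc21 | intermediate
7 | racemic 5-methyl-2-(prop-1-en-2-yl)-2,3-dihydrofuro[3,2-c]quinolin-4(5H)-one | Cn1c(=O)c2c(c3ccccc31)OC(C2)C(C)=C | intermediate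
8 | 4-hydroxy-1-methyl-3-[(1E)-3-methylbuta-1,3-dien-1-yl]quinolin-2(1H)-one | Cn1c(=O)c(/C=C/C(C)=C)c(O)c2ccccc21 | intermediate
9 | N-methylflindersine, 2,2,6-trimethyl-2H-pyrano[3,2-c]quinolin-5(6H)-one | Cn1c(=O)c2c(c3ccccc31)OC(C)(C)C=C2 | intermediate
10 | 3-[(2S)-1-(2,6-dimethyl-5-oxo-5,6-dihydro-2H-pyrano[3,2-c]quinolin-2-yl)-4-methylpent-3-en-2-yl]-4-hydroxy-1-methylquinolin-2(1H)-one, both epimers at pyran C-2 | Cn1c(=O)c2c(c3ccccc31)OC(C)(C[C@@H](C=C(C)C)c1c(O)c3ccccc3n(C)c1=O)C=C2 | intermediate
11 | ene-phenol: trans-fused 2,2,6-trimethyl-3,4-dihydro-2H-pyrano[3,2-c]quinolin-5(6H)-one whose C-3 (C-a) and C-4 (C-b) belong to a cyclohexene C-a–C-b–C-dH2–C-q(Me)=C-fH–C-cH; C-c carries 4-hydroxy-1-methyl-2-oxo-1,2-dihydroquinolin-3-yl; H-a anti to H-b and to H-c; (aR,bS,cR) | Cn1c(=O)c2c(c3ccccc31)OC(C)(C)[C@@H]1[C@@H]2CC(C)=C[C@H]1c1c(O)c3ccccc3n(C)c1=O | intermediate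
12 | paraensidimerin C: 11 with the 4-oxygen of the C-c quinolinone bonded to C-q (2-oxabicyclo[3.3.1]nonane), that oxygen cis to the quinolinone at C-c, ring fusion at C-a/C-b trans; (aR,bS,cR,qS) | Cn1c(=O)c2c(c3ccccc31)OC(C)(C)[C@@H]1[C@@H]2C[C@]2(C)C[C@H]1c1c(c3ccccc3n(C)c1=O)O2 | target

**Totals**
Total steps: 3. Longest linear sequence: 3 (1 and 2 to 4, to 7, to 12).

**Steps most likely to fail and their fallbacks**

The new step, step 3, is the most likely to fail.
- Markovnikov protonation of the isopropenyl group of 7 can drain material to the aromatic 2-isopropylfuroquinolinone.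
- 9 can act as the alkene partner through its ring double bond and give cis-fused dimers.
- Cyclisation of 10 with its pyran still closed would give the epimeric series at C-a and C-b.
- The last hydroalkoxylation has to pass through a boat and may stall at 11.
- Reversible C–C ionisation can erode the ee.

If the furan drain dominates, 7 can first be opened to 8 with KOt-Bu before the acid is added. The fallback proper uses known chemistry and sets out from 4. Condensation with 3-methylbut-2-enal in refluxing pyridine gives 9 as an isolated compound. Heating 9 neat at about 200 °C, the biomimetic thermal dimerisation known for this alkaloid family, gives the dimers as racemates. Racemic 12 is separated from its ring-fusion isomers on silica. Preparative HPLC on a chiral stationary phase then removes the mirror image ent-paraensidimerin C F1, and the route is rejoined at 12.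

Step 2 can fail through O-alkylation of 4 or through C-alkylation at the methallyl-type terminus of 5, which leads to the useless 2-methyl-2-vinyl isomer. The fallback sets out from 4. C-prenylation with 1-bromo-3-methylbut-2-ene in aqueous NaOH gives 4-hydroxy-1-methyl-3-(3-methylbut-2-en-1-yl)quinolin-2(1H)-one F2. mCPBA in CH2Cl2 epoxidises the side chain and the 4-OH opens the epoxide 5-exo to racemic 2-(2-hydroxypropan-2-yl)-5-methyl-2,3-dihydrofuro[3,2-c]quinolin-4(5H)-one F3. Dehydration with SOCl2/pyridine at 0 °C gives the isopropenyl compound, and the route is rejoined at 7.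

Step 1 can fail through bis-anilide formation or chlorination at C-4 in hot POCl3. The fallback sets out from 1. Acylation with methyl 3-chloro-3-oxopropanoate and Et3N gives methyl 3-[methyl(phenyl)amino]-3-oxopropanoate F4. LiOH hydrolysis gives 3, now isolated. P2O5 in MeSO3H at 80 °C closes the ring, and the route is rejoined at 4.

**Further compounds**
F1 | step 3 | ent-paraensidimerin C | Cn1c(=O)c2c(c3ccccc31)OC(C)(C)[C@H]1[C@H]2C[C@@]2(C)C[C@@H]1c1c(c3ccccc3n(C)c1=O)O2
F2 | step 2 | 4-hydroxy-1-methyl-3-(3-methylbut-2-en-1-yl)quinolin-2(1H)-one | Cn1c(=O)c(CC=C(C)C)c(O)c2ccccc21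
F3 | step 2 | racemic 2-(2-hydroxypropan-2-yl)-5-methyl-2,3-dihydrofuro[3,2-c]quinolin-4(5H)-one | Cn1c(=O)c2c(c3ccccc31)OC(C2)C(C)(C)O
F4 | step 1 | methyl 3-[methyl(phenyl)amino]-3-oxopropanoate | COC(=O)CC(=O)N(C)c1ccccc1
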